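**Retrosynthetic overview**
1. Acid 13 comes from its ethyl ester 12 by saponification.
2. The furan of 12 comes from the 1,4-diketone ethyl 3,6-dioxodocosanoate 11 (Paal–Knorr), carried masked as the dioxolane 10.
3. The key C2–C3 bond of 10 comes from the acyl imidazolide of ketal acid 6 plus magnesium ethyl malonate 7 (intermolecular decarboxylative Claisen condensation).
4. Acid 6 comes from ethyl 4-oxoicosanoate 4, made from the hexadecyl Grignard of 1 and ethyl succinyl chloride 2.
5. Ring order: the dioxolane (temporary protecting ring) is formed in step 2; the furan, the only ring of the target, is formed in step 5.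

Assumption: the target has no stereocentre and no stereogenic double bond, so it is achiral and no stereocontrol is needed.

**Step 1**
Reactants: 1 1-bromohexadecane; 2 ethyl 4-chloro-4-oxobutanoate (ethyl succinyl chloride)
Product: 4 ethyl 4-oxoicosanoate, via hexadecylmagnesium bromide 3 (not isolated)
Conditions: Mg, I2 (cat.), THF, 50 °C; then added to 2, Fe(acac)3 (3 mol %), THF, −78 °C, 20 min; aq. NH4Cl
Reagents that add atoms: none
Why: Grignard formation followed by iron-catalysed Grignard–acid chloride cross-coupling (acylation), which at −78 °C is far faster than attack on the ethyl ester or on the product ketone, so the γ-keto ester forms without over-addition.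

**Step 2**
Reactants: 4 ethyl 4-oxoicosanoate
Product: 5 ethyl 3-(2-hexadecyl-1,3-dioxolan-2-yl)propanoate
Conditions: HOCH2CH2OH (3 equiv), p-TsOH·H2O (5 mol %), toluene, reflux, Dean–Stark
Reagents that add atoms: ethylene glycol, OCCO
Why: Acid-catalysed ketalisation driven by azeotropic water removal masks the ketone as a base-stable dioxolane, so it cannot be attacked or enolised in the condensation step.

**Step 3**
Reactants: 5 ethyl 3-(2-hexadecyl-1,3-dioxolan-2-yl)propanoate
Product: 6 3-(2-hexadecyl-1,3-dioxolan-2-yl)propanoic acid
Conditions: LiOH·H2O (3 equiv), THF/EtOH/H2O, 40 °C; then 1 M HCl to pH 4–5, 0 °C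
Reagents that add atoms: lithium hydroxide, [Li+].[OH-]
Why: Saponification (base-mediated ester hydrolysis) leaves the dioxolane untouched, and the cold, mildly acidic work-up frees the acid without cleaving the ketal.

**Step 4 (key step)**
Reactants: 6 3-(2-hexadecyl-1,3-dioxolan-2-yl)propanoic acid; 7 magnesium bis(3-ethoxy-3-oxopropanoate) (magnesium ethyl malonate)
Product: 10 ethyl 5-(2-hexadecyl-1,3-dioxolan-2-yl)-3-oxopentanoate, via acyl imidazolide 8 (not isolated), via acylmalonic half-ester 9 (not isolated)
Conditions: CDI (1.2 equiv), THF, rt, 2 h; then 7 (1.0 equiv), THF, rt → 40 °C, 16 h; cold 0.5 M HCl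
Reagents that add atoms: none
Why: Masamune–Brooks decarboxylative Claisen condensation, in which the neutral magnesium-chelated malonate half-ester enolate is C-acylated by the acyl imidazolide and loss of CO2 gives one β-keto ester with no self-condensation and no strong base near the ketal.

**Step 5**
Reactants: 10 ethyl 5-(2-hexadecyl-1,3-dioxolan-2-yl)-3-oxopentanoate
Product: 12 ethyl 2-(5-hexadecylfuran-2-yl)acetate, via ethyl 3,6-dioxodocosanoate 11 (not isolated)
Conditions: p-TsOH·H2O (0.2 equiv), toluene, 80 °C → reflux
Reagents that add atoms: none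
Why: Acid-catalysed deketalisation unmasks the 1,4-diketone, which undergoes Paal–Knorr cyclodehydration driven by furan aromatisation; the water released by cyclisation feeds the ketal hydrolysis, and any glycol ester formed by transesterification converges in step 6.

**Step 6**
Reactants: 12 ethyl 2-(5-hexadecylfuran-2-yl)acetate
Product: 13 2-(5-hexadecylfuran-2-yl)acetic acid
Conditions: LiOH·H2O (3 equiv), THF/MeOH/H2O, rt; then 1 M HCl to pH 3, 0 °C
Reagents that add atoms: lithium hydroxide, [Li+].[OH-]
Why: Saponification of the ethyl ester; the 2,5-dialkylfuran is inert to hydroxide and survives the brief cold acidification that liberates the acid.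

**Compound list**
1 | 1-bromohexadecane | CCCCCCCCCCCCCCCCBr | starting material
2 | ethyl 4-chloro-4-oxobutanoate | CCOC(=O)CCC(=O)Cl | starting material
3 | hexadecylmagnesium bromide | CCCCCCCCCCCCCCCC[Mg]Br | intermediate
4 | ethyl 4-oxoicosanoate | CCCCCCCCCCCCCCCCC(=O)CCC(=O)OCC | intermediate
5 | ethyl 3-(2-hexadecyl-1,3-dioxolan-2-yl)propanoate | CCCCCCCCCCCCCCCCC1(CCC(=O)OCC)OCCO1 | intermediate
6 | 3-(2-hexadecyl-1,3-dioxolan-2-yl)propanoic acid | CCCCCCCCCCCCCCCCC1(CCC(=O)O)OCCO1 | intermediate
7 | magnesium bis(3-ethoxy-3-oxopropanoate) | CCOC(=O)CC(=O)[O-].CCOC(=O)CC(=O)[O-].[Mg+2] | starting material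
8 | 1-[3-(2-hexadecyl-1,3-dioxolan-2-yl)propanoyl]-1H-imidazole (acyl imidazolide) | CCCCCCCCCCCCCCCCC1(CCC(=O)n2ccnc2)OCCO1 | intermediate
9 | 2-(ethoxycarbonyl)-5-(2-hexadecyl-1,3-dioxolan-2-yl)-3-oxopentanoic acid (acylmalonic half-ester, present as its magnesium salt) | CCCCCCCCCCCCCCCCC1(CCC(=O)C(C(=O)O)C(=O)OCC)OCCO1 | intermediate
10 | ethyl 5-(2-hexadecyl-1,3-dioxolan-2-yl)-3-oxopentanoate | CCCCCCCCCCCCCCCCC1(CCC(=O)CC(=O)OCC)OCCO1 | intermediate
11 | ethyl 3,6-dioxodocosanoate | CCCCCCCCCCCCCCCCC(=O)CCC(=O)CC(=O)OCC | intermediate
12 | ethyl 2-(5-hexadecylfuran-2-yl)acetate | CCCCCCCCCCCCCCCCc1ccc(CC(=O)OCC)o1 | intermediate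
13 | 2-(5-hexadecylfuran-2-yl)acetic acid | CCCCCCCCCCCCCCCCc1ccc(CC(=O)O)o1 | target

**Total step count:** 6
**Longest linear sequence:** 6 steps (1 → 4 → 5 → 6 → 10 → 12 → 13)

**Three steps most likely to fail, with fallbacks**

Step 1 could suffer from Wurtz homocoupling while the Grignard forms, and from over-addition to the new ketone or attack at the ester. The fallback sets out from 3 and comes back at 4. Reagent 3 is added inversely to succinic anhydride (THF, −40 → 0 °C). Ring opening gives a magnesium carboxylate that shields the ketone from a second addition, and HCl work-up gives crystalline 4-oxoicosanoic acid F1. Fischer esterification (EtOH, cat. H2SO4, reflux) then returns 4.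

Step 4 could suffer from sluggish C-acylation of the magnesium malonate, incomplete decarboxylation, or ketal loss on work-up. The fallback sets out from 6 and comes back at 10. Acid 6 is activated with CDI as before to give 8, which is intercepted with MeNHOMe·HCl (THF, rt) to give the Weinreb amide 3-(2-hexadecyl-1,3-dioxolan-2-yl)-N-methoxy-N-methylpropanamide F2. F2 acylates ethyl lithioacetate F3 (from ethyl acetate and LDA, THF, −78 °C, 2.5 equiv) in a direct crossed Claisen-type condensation. N,O-chelation holds the reaction at the mono-adduct stage, and NH4Cl work-up releases 10 under basic-to-neutral conditions that are safe for the ketal.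

Step 5 could suffer from acid-promoted oligomerisation of the electron-rich furan, stalling at the exocyclic furan-2(3H)-ylidene acetate isomer, or hydrolysis and decarboxylation of the β-keto ester if the mixture is wet. The fallback sets out from 1 and comes back at 12, so the furan ring is bought rather than made. Furan is lithiated (n-BuLi, THF, 0 °C) to 2-furyllithium F4, which is alkylated with 1 (THF, rt → 50 °C) to give 2-hexadecylfuran F5. Oxidative radical alkylation at the free α-position then gives 12 directly, using S-(2-ethoxy-2-oxoethyl) O-ethyl dithiocarbonate and dilauroyl peroxide (1.3 equiv) in 1,2-dichloroethane at reflux. The electrophilic ester-substituted radical adds at C5, the adduct is oxidised by the peroxide and rearomatises by proton loss, and 12 continues to step 6.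

**Further compounds**
F1 | step 1 | 4-oxoicosanoic acid | CCCCCCCCCCCCCCCCC(=O)CCC(=O)O
F2 | step 4 | 3-(2-hexadecyl-1,3-dioxolan-2-yl)-N-methoxy-N-methylpropanamide | CCCCCCCCCCCCCCCCC1(CCC(=O)N(C)OC)OCCO1
F3 | step 4 | ethyl lithioacetate (lithium enolate of ethyl acetate) | C=C([O-])OCC.[Li+]
F4 | step 5 | 2-furyllithium | [Li]c1ccco1
F5 | step 5 | 2-hexadecylfuran | CCCCCCCCCCCCCCCCc1ccco1
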